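A single half-life of L cannot serve both earlier runs: first-order loss uses the same percent of any charge in a given time, yet by 50.0 min Monday's run has used 31.8% and Wednesday's only 24.2%.

| flask | L | G | remark | time |
|---|---|---|---|---|
| Monday's | 12 mM | 9 mM (held) | run made earlier |  |
| Wednesday's | 18 mM | 9 mM (held) | run made earlier |  |
| flask | 24 mM | 9.0 mM (held) |  | 40 min |

| run | time / min | L / % | J / % |
|---|---|---|---|
| Monday's | 6.00 | 97.8 | 1.6 |
| Monday's | 15.0 | 95.7 | 8.1 |
| Monday's | 30.0 | 81.7 | 15.4 |
| Monday's | 50.0 | 68.2 | 24.0 |
| Wednesday's | 6.00 | 98.5 | 0.5 |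
| Wednesday's | 15.0 | 95.4 | 3.7 |
| Wednesday's | 30.0 | 84.8 | 10.9 |
| Wednesday's | 50.0 | 75.8 | 19.6 |

(readings scatter by 1 percentage point)

- at the start none of G is in solution
- the earlier runs do not show how much of Q is bound; that part of a forecast is a guess

* part of the L that has reacted at 40 min
* share of the unused Q that is free and not bound as X, at 40 min

So count in mM, not percent. A straight line between the readings at 30.0 min and 50.0 min gives, at 40 min, 3.01 mM of L used in Monday's run and 3.55 mM in Wednesday's. Wednesday's charge is 1.50 times Monday's, but its L used is just 1.18 times as much, with G held at 9 mM in both. At 40 min Wednesday's run stands lower than Monday's in percent of its charge and higher in mM.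

Call n the apparent order in L: the logarithm of the ratio of mM used divided by the logarithm of the ratio of charges. Here n is 0.407, a reading that carries the scatter. Taken from Wednesday's run to your flask, my own reckoning gives 3.99 mM used, or 16.6%.

The forecast, reckoned its own way, says 16% (11% to 21%) for c and 50% (15% to 85%) for fr, adding “free share is therefore a guess”.

The flask gives c = 18.1% and fr = 40.1%. That c is 4.36 mM of L used, more than the 3.99 mM that n carried from Wednesday's run. At 40.0 min the flask holds 2.79 mM of free Q beside 4.17 mM of X.

    G ⇌ Q, rate k1*(csat - [Q]) (kL = 6.93 × 10⁻⁴ /s)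
    L + Q → E + J (k = 0.0380 /M/s)
    Q + E ⇌ X, settled at all times (K = 8000 /M)
    J ⇌ D (K = 0.390, k = 5.09 × 10⁻⁴ /s)

Now take the flask with 9.6 mM of L. From Monday's run, n gives 2.74 mM used, or 28.5%; the computed c there is 25.8%.

The earlier runs and the new flask come from a simulation with made-up constants; the scatter is artificial.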